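**Plan**

- Retrosynthesis: both bonds from the arene to the dihydropyran ring (aryl C4a–C4 and aryl C8a–O1) are cut together, giving 4-iodo-3-methylanisole and a γ-bromo tertiary alcohol that carries the whole bicyclic enone. The enone is then cut at C6–CH2 (epoxide-derived carbanion plus a transposable enone), at C5–CH2 (Stille), at the angular C–CH3 bond (cuprate) and at the two Robinson bonds.
- Enabling feature: in the chroman the ether oxygen (on C8a) and the benzylic CH2 (on C4a) sit on adjacent arene carbons, and the next carbon (C8) carries a methyl group. An ortho-methyl aryl iodide can therefore be ortho-alkylated and ipso-etherified through a temporary aryl–norbornyl palladacycle that is built and cleaved within the step; the tertiary alkoxide three carbons from the bromide closes the six-membered ring.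
- Forward order: cyclopentanone, then the cyclohexenone ring (Robinson), then the second quaternary carbon, then the enone carrying both CH2–C(OH) arms, and last the arene and the dihydropyran ring. The arene is attached last because a β-aryloxy carbanion could not be used earlier.
- Stereochemistry: the first quaternary centre comes from the Michael addition of the (S)-1-phenylethylamine ketimine, the second from cis-selective cuprate addition. The carbinol centre comes from a catalytic asymmetric Corey–Chaykovsky epoxidation and is never touched again, because the last C–O bond is made at the aryl carbon.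

Key step: step 14

Remark: the two ring-fusion methyl groups are cis (both centres S in the target). In step 2 the BINOL antipode is the one that gives the R epoxide, to be fixed by correlation of that epoxide with (R)-2-methylbutane-1,2,4-triol.

**Route**

Step 1
Reactants: 1 4-hydroxybutan-2-one
Product: 2 4-[(tert-butyldimethylsilyl)oxy]butan-2-one
Conditions: TBSCl, imidazole, CH2Cl2, 0 °C to rt
Reagents that add atoms: tert-butyldimethylsilyl chloride, CC(C)(C)[Si](C)(C)Cl
Why: Imidazole-promoted silylation of the primary alcohol gives an ether that should survive the ylide, arenide and chromium reagents used later and is removed by fluoride in step 12.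

Step 2
Reactants: 2 4-[(tert-butyldimethylsilyl)oxy]butan-2-one
Product: 3 (2R)-2-{2-[(tert-butyldimethylsilyl)oxy]ethyl}-2-methyloxirane
Conditions: Me3S(O)I, NaH, THF, rt; then 2, LaLi3(binaphthoxide)3 (5 mol %, BINOL antipode that gives the R epoxide), tris(2,4,6-trimethoxyphenyl)phosphine oxide (5 mol %), MS 5 Å, THF, rt
Reagents that add atoms: trimethylsulfoxonium iodide, C[S+](C)(C)=O.[I-]
Why: Catalytic asymmetric Corey–Chaykovsky epoxidation of a methyl ketone, in which the lanthanum–lithium binaphthoxide binds ketone and sulfoxonium methylide and differentiates the carbonyl faces (CH3 against CH2CH2OSi), should set the tertiary C–O stereocentre as R.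

Step 3
Reactants: 4 2-methylcyclopentan-1-one (racemic); 5 (S)-1-phenylethylamine; 6 but-3-en-2-one
Product: 9 (2R)-2-methyl-2-(3-oxobutyl)cyclopentan-1-one, via chiral ketimine 7 (not isolated), via Michael adduct ketimine 8 (not isolated)
Conditions: 4, 5, toluene, reflux, Dean–Stark; concentrate; 6, THF, 40 °C; then 20% aq. AcOH, rt
Reagents that add atoms: water, O
Why: Deracemising Michael addition through the more substituted secondary enamine tautomer of the chiral ketimine (aza-ene-like transition state, attack anti to the phenyl group of the auxiliary) should create the quaternary carbon as R, by analogy with the 2-methylcyclohexanone series, and acidic hydrolysis frees the 1,5-diketone and the amine.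

Step 4
Reactants: 9 (2R)-2-methyl-2-(3-oxobutyl)cyclopentan-1-one
Product: 10 (7aR)-7a-methyl-1,2,3,6,7,7a-hexahydro-5H-inden-5-one
Conditions: NaOMe, MeOH, 60 °C
Reagents that add atoms: none
Why: Intramolecular aldol condensation (second half of a Robinson annulation) of the methyl ketone enolate onto the ring ketone and dehydration should give the conjugated bicyclic enone; the quaternary centre cannot epimerise.

Step 5
Reactants: 10 (7aR)-7a-methyl-1,2,3,6,7,7a-hexahydro-5H-inden-5-one
Product: 11 (3aS,7aR)-3a,7a-dimethyloctahydro-5H-inden-5-one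
Conditions: Me2CuLi (from MeLi, CuI), Et2O, 0 °C; aq. NH4Cl
Reagents that add atoms: lithium dimethylcuprate, C[Cu-]C.[Li+] (from methyllithium, C[Li], and CuI)
Why: Conjugate addition of lithium dimethylcuprate (Me2CuLi) to the β,β-disubstituted enone should deliver methyl to the ring-fusion carbon on the face that gives the cis-fused hydrindane, that is cis to the angular methyl group, setting the second quaternary stereocentre (3aS).

Step 6
Reactants: 11 (3aS,7aR)-3a,7a-dimethyloctahydro-5H-inden-5-one
Product: 12 (3aS,7aR)-3a,7a-dimethyl-1,2,3,3a,4,7a-hexahydro-5H-inden-5-one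
Conditions: Pd(O2CCF3)2 (5 mol %), DMSO (10 mol %), O2 (1 atm), AcOH, 80 °C
Reagents that add atoms: none
Why: Palladium-catalysed aerobic α,β-dehydrogenation of a cyclohexanone (palladium enolate, β-hydride elimination, reoxidation by O2) can only give the C6–C7 enone, because the other β-carbon (C3a) is quaternary, and for the same reason no second dehydrogenation is possible.

Step 7
Reactants: 12 (3aS,7aR)-3a,7a-dimethyl-1,2,3,3a,4,7a-hexahydro-5H-inden-5-one
Product: 13 (3aS,7aR)-6-iodo-3a,7a-dimethyl-1,2,3,3a,4,7a-hexahydro-5H-inden-5-one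
Conditions: I2, pyridine, CH2Cl2, 0 °C to rt
Reagents that add atoms: iodine, [I][I]
Why: α-Iodination of the enone by conjugate addition of pyridine, iodination of the enolate and loss of pyridine (Baylis–Hillman-type addition–elimination) is well precedented for cyclohexenones whose β-carbon is flanked by a quaternary centre.

Step 8
Reactants: 13 (3aS,7aR)-6-iodo-3a,7a-dimethyl-1,2,3,3a,4,7a-hexahydro-5H-inden-5-one; 14 tributyl(2-methylprop-2-en-1-yl)stannane
Product: 15 (3aS,7aR)-3a,7a-dimethyl-6-(2-methylprop-2-en-1-yl)-1,2,3,3a,4,7a-hexahydro-5H-inden-5-one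
Conditions: Pd2(dba)3 (2.5 mol %), AsPh3 (10 mol %), CuI (10 mol %), NMP, 50 °C
Reagents that add atoms: none
Why: Stille coupling of an α-iodoenone with an allylic stannane under triphenylarsine/CuI acceleration should install the methallyl arm; its two CH2 termini are equivalent in substitution, so no allylic regiochemistry arises.

Step 9
Reactants: 3 (2R)-2-{2-[(tert-butyldimethylsilyl)oxy]ethyl}-2-methyloxirane; 15 (3aS,7aR)-3a,7a-dimethyl-6-(2-methylprop-2-en-1-yl)-1,2,3,3a,4,7a-hexahydro-5H-inden-5-one
Product: 17 (3aS,7aR)-5-[(2R)-4-[(tert-butyldimethylsilyl)oxy]-2-hydroxy-2-methylbutyl]-3a,7a-dimethyl-6-(2-methylprop-2-en-1-yl)-2,3,3a,4,5,7a-hexahydro-1H-inden-5-ol (both C5 epimers), via β-lithioalkoxide dianion 16 (not isolated)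
Conditions: 3 (2.5 equiv), lithium 4,4'-di-tert-butylbiphenylide (LiDBB, 1.95 equiv per 3), THF, −78 °C; CeCl3, −78 °C; then 15, −78 to −40 °C; aq. NH4Cl
Reagents that add atoms: none
Why: Reductive lithiation of the 2,2-disubstituted epoxide by the arene radical anion should cleave the CH2–O bond to the primary carbanion bearing a tertiary lithium alkoxide (loss of Li2O is slow at −78 °C), and in the presence of CeCl3 this less basic, more oxophilic carbanion should add 1,2 to the hindered enone carbonyl; the carbinol stereocentre is untouched and the new C5 centre is destroyed in step 10.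

Step 10
Reactants: 17 (3aS,7aR)-5-[(2R)-4-[(tert-butyldimethylsilyl)oxy]-2-hydroxy-2-methylbutyl]-3a,7a-dimethyl-6-(2-methylprop-2-en-1-yl)-2,3,3a,4,5,7a-hexahydro-1H-inden-5-ol
Product: 18 (3aS,7aS)-6-[(2S)-4-[(tert-butyldimethylsilyl)oxy]-2-hydroxy-2-methylbutyl]-3a,7a-dimethyl-5-(2-methylprop-2-en-1-yl)-1,2,3,3a,7,7a-hexahydro-4H-inden-4-one
Conditions: pyridinium chlorochromate (C5H5NH[CrO3Cl]), MS 4 Å, CH2Cl2, rt
Reagents that add atoms: pyridinium chlorochromate, [O-][Cr](=O)(=O)Cl.c1cc[nH+]cc1
Why: Babler–Dauben oxidative transposition, in which the tertiary allylic chromate ester undergoes a [3,3] shift to the secondary allylic chromate (whose C–O oxygen comes from the chromium reagent) that is then oxidised, should place the carbonyl next to the quaternary carbon and the double bond between the two side-chain-bearing carbons; the stereodescriptor of the carbinol changes from R to S only through a change of ligand priorities.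

Step 11
Reactants: 18 (3aS,7aS)-6-[(2S)-4-[(tert-butyldimethylsilyl)oxy]-2-hydroxy-2-methylbutyl]-3a,7a-dimethyl-5-(2-methylprop-2-en-1-yl)-1,2,3,3a,7,7a-hexahydro-4H-inden-4-one
Product: 19 (3aS,7aS)-6-[(2S)-4-[(tert-butyldimethylsilyl)oxy]-2-hydroxy-2-methylbutyl]-5-(2-hydroxy-2-methylpropyl)-3a,7a-dimethyl-1,2,3,3a,7,7a-hexahydro-4H-inden-4-one
Conditions: Co(acac)2 (20 mol %), PhSiH3, O2 (1 atm), i-PrOH/THF, rt
Reagents that add atoms: dioxygen, O=O
Why: Mukaiyama hydration (hydrogen-atom transfer from a cobalt hydride to the 1,1-disubstituted alkene, capture of the tertiary radical by O2, reduction of the peroxide) is Markovnikov-selective and should leave the hindered, electron-poor tetrasubstituted enone alone.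

Step 12
Reactants: 19 (3aS,7aS)-6-[(2S)-4-[(tert-butyldimethylsilyl)oxy]-2-hydroxy-2-methylbutyl]-5-(2-hydroxy-2-methylpropyl)-3a,7a-dimethyl-1,2,3,3a,7,7a-hexahydro-4H-inden-4-one
Product: 20 (3aS,7aS)-6-[(2S)-2,4-dihydroxy-2-methylbutyl]-5-(2-hydroxy-2-methylpropyl)-3a,7a-dimethyl-1,2,3,3a,7,7a-hexahydro-4H-inden-4-one
Conditions: Bu4NF, THF, 0 °C to rt
Reagents that add atoms: none
Why: Fluoride cleavage of the primary silyl ether; the tertiary alcohols and the enone are inert.

Step 13
Reactants: 20 (3aS,7aS)-6-[(2S)-2,4-dihydroxy-2-methylbutyl]-5-(2-hydroxy-2-methylpropyl)-3a,7a-dimethyl-1,2,3,3a,7,7a-hexahydro-4H-inden-4-one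
Product: 21 (3aS,7aS)-6-[(2S)-4-bromo-2-hydroxy-2-methylbutyl]-5-(2-hydroxy-2-methylpropyl)-3a,7a-dimethyl-1,2,3,3a,7,7a-hexahydro-4H-inden-4-one
Conditions: CBr4, PPh3, CH2Cl2, 0 °C
Reagents that add atoms: carbon tetrabromide, BrC(Br)(Br)Br
Why: Appel reaction, in which only the primary alcohol forms an alkoxyphosphonium ion that bromide can displace (SN2); the two tertiary alcohols are too hindered at 0 °C.

Step 14
Reactants: 21 (3aS,7aS)-6-[(2S)-4-bromo-2-hydroxy-2-methylbutyl]-5-(2-hydroxy-2-methylpropyl)-3a,7a-dimethyl-1,2,3,3a,7,7a-hexahydro-4H-inden-4-one; 22 1-iodo-4-methoxy-2-methylbenzene (4-iodo-3-methylanisole, 1.5 equiv)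
Product: 23 (3aS,7aS)-5-(2-hydroxy-2-methylpropyl)-6-{[(2R)-6-methoxy-2,8-dimethyl-3,4-dihydro-2H-chromen-2-yl]methyl}-3a,7a-dimethyl-1,2,3,3a,7,7a-hexahydro-4H-inden-4-one (CNP0224132.1)
Conditions: Pd(OAc)2 (10 mol %), RuPhos (20 mol %), norbornene (1 equiv), Cs2CO3 (3 equiv), 1,4-dioxane, 100 °C
Reagents that add atoms: none
Why: Proposed new method: zerovalent palladium inserts into the C–I bond of 22, norbornene is carbopalladated and base-assisted C–H palladation at the only free ortho carbon gives a five-membered aryl–norbornyl palladacycle, which takes up the primary C–Br bond of 21 (SN2-type oxidative addition to tetravalent palladium) and forms the aryl–CH2 bond by reductive elimination; with both ortho positions now substituted, norbornene is expelled by β-carbon elimination and the divalent arylpalladium is captured by the tethered tertiary alkoxide, C–O reductive elimination closing the ring. The closest known reaction types are the Catellani ortho-alkylation of ortho-substituted aryl iodides with primary alkyl halides, the palladium/norbornene annulation of aryl iodides with epoxides that ends in ipso C–O bond formation to 2,3-dihydrobenzofurans, and the palladium-catalysed intramolecular etherification of aryl halides with tertiary alcohols to 2,2-disubstituted chromans; new here is a γ-bromo tertiary alcohol as the bifunctional partner, so that the ipso step closes a six-membered ring. The dihydropyran ring is closed as a formal (4+2) annulation of the C–C–C–O unit onto two adjacent arene carbons, the ring-forming event being reductive elimination from a seven-membered oxapalladacycle. No stereocentre is created: the carbinol configuration from step 2 is retained because the new C–O bond is made at the aryl carbon and no bond to the carbinol carbon is broken, and the tertiary alkoxide has no carbinol hydrogen for β-hydride elimination. Site selectivity (C–C at the ring carbon meta to OMe, C–O at the former C–I carbon) is secured by the C-methyl group, which blocks the second ortho position and supplies the ortho substituent that norbornene extrusion needs; Heck-type termination is disfavoured by the hindered tetrasubstituted enone and oxetane formation by the weak carbonate base.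

**Compound list**

1 | 4-hydroxybutan-2-one | CC(=O)CCO | starting material
2 | 4-[(tert-butyldimethylsilyl)oxy]butan-2-one | CC(=O)CCO[Si](C)(C)C(C)(C)C | intermediate
3 | (2R)-2-{2-[(tert-butyldimethylsilyl)oxy]ethyl}-2-methyloxirane | CC(C)(C)[Si](C)(C)OCC[C@]1(C)CO1 | intermediate
4 | 2-methylcyclopentan-1-one (racemic) | CC1CCCC1=O | starting material
5 | (S)-1-phenylethylamine | C[C@H](N)c1ccccc1 | starting material
6 | but-3-en-2-one (methyl vinyl ketone) | CC(=O)C=C | starting material
7 | 2-methyl-N-[(1S)-1-phenylethyl]cyclopentan-1-imine (in equilibrium with its secondary enamine) | CC1CCCC1=N[C@@H](C)c1ccccc1 | intermediate (not isolated)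
8 | 4-[(1R)-1-methyl-2-{[(1S)-1-phenylethyl]imino}cyclopentyl]butan-2-one | CC(=O)CC[C@@]1(C)CCCC1=N[C@@H](C)c1ccccc1 | intermediate (not isolated)
9 | (2R)-2-methyl-2-(3-oxobutyl)cyclopentan-1-one | CC(=O)CC[C@@]1(C)CCCC1=O | intermediate
10 | (7aR)-7a-methyl-1,2,3,6,7,7a-hexahydro-5H-inden-5-one | O=C1CC[C@@]2(C)CCCC2=C1 | intermediate
11 | (3aS,7aR)-3a,7a-dimethyloctahydro-5H-inden-5-one (cis ring fusion) | O=C1CC[C@@]2(C)CCC[C@@]2(C)C1 | intermediate
12 | (3aS,7aR)-3a,7a-dimethyl-1,2,3,3a,4,7a-hexahydro-5H-inden-5-one | O=C1C=C[C@@]2(C)CCC[C@@]2(C)C1 | intermediate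
13 | (3aS,7aR)-6-iodo-3a,7a-dimethyl-1,2,3,3a,4,7a-hexahydro-5H-inden-5-one | O=C1C(I)=C[C@@]2(C)CCC[C@@]2(C)C1 | intermediate
14 | tributyl(2-methylprop-2-en-1-yl)stannane | CCCC[Sn](CCCC)(CCCC)CC(C)=C | starting material
15 | (3aS,7aR)-3a,7a-dimethyl-6-(2-methylprop-2-en-1-yl)-1,2,3,3a,4,7a-hexahydro-5H-inden-5-one | O=C1C(CC(C)=C)=C[C@@]2(C)CCC[C@@]2(C)C1 | intermediate
16 | lithium (2S)-4-[(tert-butyldimethylsilyl)oxy]-1-lithio-2-methylbutan-2-olate | [Li]C[C@@](C)(CCO[Si](C)(C)C(C)(C)C)O[Li] | intermediate (not isolated)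
17 | (3aS,7aR)-5-[(2R)-4-[(tert-butyldimethylsilyl)oxy]-2-hydroxy-2-methylbutyl]-3a,7a-dimethyl-6-(2-methylprop-2-en-1-yl)-2,3,3a,4,5,7a-hexahydro-1H-inden-5-ol (both C5 epimers) | CC(C)(C)[Si](C)(C)OCC[C@](C)(CC1(O)C(CC(C)=C)=C[C@@]2(C)CCC[C@@]2(C)C1)O | intermediate
18 | (3aS,7aS)-6-[(2S)-4-[(tert-butyldimethylsilyl)oxy]-2-hydroxy-2-methylbutyl]-3a,7a-dimethyl-5-(2-methylprop-2-en-1-yl)-1,2,3,3a,7,7a-hexahydro-4H-inden-4-one | CC(C)(C)[Si](C)(C)OCC[C@](C)(CC1=C(CC(C)=C)C(=O)[C@@]2(C)CCC[C@@]2(C)C1)O | intermediate
19 | (3aS,7aS)-6-[(2S)-4-[(tert-butyldimethylsilyl)oxy]-2-hydroxy-2-methylbutyl]-5-(2-hydroxy-2-methylpropyl)-3a,7a-dimethyl-1,2,3,3a,7,7a-hexahydro-4H-inden-4-one | CC(C)(C)[Si](C)(C)OCC[C@](C)(CC1=C(CC(C)(C)O)C(=O)[C@@]2(C)CCC[C@@]2(C)C1)O | intermediate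
20 | (3aS,7aS)-6-[(2S)-2,4-dihydroxy-2-methylbutyl]-5-(2-hydroxy-2-methylpropyl)-3a,7a-dimethyl-1,2,3,3a,7,7a-hexahydro-4H-inden-4-one | OCC[C@](C)(CC1=C(CC(C)(C)O)C(=O)[C@@]2(C)CCC[C@@]2(C)C1)O | intermediate
21 | (3aS,7aS)-6-[(2S)-4-bromo-2-hydroxy-2-methylbutyl]-5-(2-hydroxy-2-methylpropyl)-3a,7a-dimethyl-1,2,3,3a,7,7a-hexahydro-4H-inden-4-one | BrCC[C@](C)(CC1=C(CC(C)(C)O)C(=O)[C@@]2(C)CCC[C@@]2(C)C1)O | intermediate
22 | 1-iodo-4-methoxy-2-methylbenzene (4-iodo-3-methylanisole) | COc1ccc(I)c(C)c1 | starting material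
23 | (3aS,7aS)-5-(2-hydroxy-2-methylpropyl)-6-{[(2R)-6-methoxy-2,8-dimethyl-3,4-dihydro-2H-chromen-2-yl]methyl}-3a,7a-dimethyl-1,2,3,3a,7,7a-hexahydro-4H-inden-4-one | COc1cc(C)c2c(c1)CC[C@](C)(CC1=C(CC(C)(C)O)C(=O)[C@@]3(C)CCC[C@@]3(C)C1)O2 | target

**Step count and risks**

Total steps: 14. Longest linear sequence: 12 steps (steps 3 to 14, from 2-methylcyclopentan-1-one 4).

Steps most likely to fail:

1. Step 14. The relay may stall after oxidative addition (protodepalladation or norbornene-containing by-products), or the γ-bromo alkoxide may close to an oxetane before it meets the palladacycle. The tertiary alkoxide may also fragment by vinylogous retro-aldol cleavage, or its C–O reductive elimination may be too slow. Fallback from 21 back to 23, making the two bonds one after the other by known reactions: commercial 4-methoxy-2-methylaniline F1 is brominated ortho to nitrogen (NBS, MeCN, 0 °C) to 2-bromo-4-methoxy-6-methylaniline F2. Sandmeyer chlorination of F2 (t-BuONO, CuCl2, MeCN) gives 1-bromo-2-chloro-5-methoxy-3-methylbenzene F3. Nickel-catalysed cross-electrophile coupling of F3 at its C–Br bond with bromide 21 (NiI2, 4,4'-di-tert-butyl-2,2'-bipyridine, NaI, Zn, DMA, 60 °C) gives the aryl chloride (3aS,7aS)-6-[(2R)-4-(2-chloro-5-methoxy-3-methylphenyl)-2-hydroxy-2-methylbutyl]-5-(2-hydroxy-2-methylpropyl)-3a,7a-dimethyl-1,2,3,3a,7,7a-hexahydro-4H-inden-4-one F4. Buchwald–Hartwig-type intramolecular etherification of F4 (Pd(OAc)2, t-BuXPhos, Cs2CO3, toluene, 100 °C) then forms the aryl–O bond without touching the carbinol carbon and gives 23.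

2. Step 9. The β-lithioalkoxide may be lost by elimination, the hindered ketone may be enolised at C4 instead of attacked, or residual arenide may transfer an electron to the enone. Fallback from 3 (and 15) back to 17, carrying the same carbon as a sulfone-stabilised carbanion: epoxide 3 is opened with PhSO2Na (DMF, 80 °C) to the hydroxy sulfone (2R)-4-[(tert-butyldimethylsilyl)oxy]-2-methyl-1-(phenylsulfonyl)butan-2-ol F5. The dianion of F5 (n-BuLi, 2 equiv, THF, −78 °C) adds to the carbonyl of 15 to give the diol sulfone (3aS,7aR)-5-[(2R)-4-[(tert-butyldimethylsilyl)oxy]-2-hydroxy-2-methyl-1-(phenylsulfonyl)butyl]-3a,7a-dimethyl-6-(2-methylprop-2-en-1-yl)-2,3,3a,4,5,7a-hexahydro-1H-inden-5-ol F6. Reductive desulfonylation of F6 with sodium amalgam (Na/Hg, Na2HPO4, MeOH, −20 °C) returns 17.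

3. Step 10. Ionisation of the tertiary allylic chromate may outrun the sigmatropic shift, so that the allyl cation is captured by the free tertiary hydroxyl (six-membered cyclic ether) or loses a proton to give dienes. Fallback from 17 back to 18, separating transposition from oxidation: Ph3SiOReO3 (2 mol %, Et2O, −50 to 0 °C) should equilibrate 17 to the secondary allylic alcohol with the tetrasubstituted double bond, (3aS,7aS)-6-[(2S)-4-[(tert-butyldimethylsilyl)oxy]-2-hydroxy-2-methylbutyl]-3a,7a-dimethyl-5-(2-methylprop-2-en-1-yl)-2,3,3a,4,7,7a-hexahydro-1H-inden-4-ol F7. Dess–Martin periodinane (NaHCO3, CH2Cl2, rt) then oxidises F7 to 18.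

**Further compounds**

F1 | step 14 | 4-methoxy-2-methylaniline (commercial) | COc1ccc(N)c(C)c1
F2 | step 14 | 2-bromo-4-methoxy-6-methylaniline | COc1cc(C)c(N)c(Br)c1
F3 | step 14 | 1-bromo-2-chloro-5-methoxy-3-methylbenzene | COc1cc(C)c(Cl)c(Br)c1
F4 | step 14 | (3aS,7aS)-6-[(2R)-4-(2-chloro-5-methoxy-3-methylphenyl)-2-hydroxy-2-methylbutyl]-5-(2-hydroxy-2-methylpropyl)-3a,7a-dimethyl-1,2,3,3a,7,7a-hexahydro-4H-inden-4-one | COc1cc(C)c(Cl)c(c1)CC[C@](C)(CC1=C(CC(C)(C)O)C(=O)[C@@]2(C)CCC[C@@]2(C)C1)O
F5 | step 9 | (2R)-4-[(tert-butyldimethylsilyl)oxy]-2-methyl-1-(phenylsulfonyl)butan-2-ol | CC(C)(C)[Si](C)(C)OCC[C@](C)(CS(=O)(=O)c1ccccc1)O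
F6 | step 9 | (3aS,7aR)-5-[(2R)-4-[(tert-butyldimethylsilyl)oxy]-2-hydroxy-2-methyl-1-(phenylsulfonyl)butyl]-3a,7a-dimethyl-6-(2-methylprop-2-en-1-yl)-2,3,3a,4,5,7a-hexahydro-1H-inden-5-ol (mixture at the two new centres) | CC(C)(C)[Si](C)(C)OCC[C@](C)(C(C1(O)C(CC(C)=C)=C[C@@]2(C)CCC[C@@]2(C)C1)S(=O)(=O)c1ccccc1)O
F7 | step 10 | (3aS,7aS)-6-[(2S)-4-[(tert-butyldimethylsilyl)oxy]-2-hydroxy-2-methylbutyl]-3a,7a-dimethyl-5-(2-methylprop-2-en-1-yl)-2,3,3a,4,7,7a-hexahydro-1H-inden-4-ol (both C4 epimers) | CC(C)(C)[Si](C)(C)OCC[C@](C)(CC1=C(CC(C)=C)C(O)[C@@]2(C)CCC[C@@]2(C)C1)O
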